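## Structural features

The target (C20H32O5) is a labdane-type diterpenoid. A trans-fused decalin (ring A C1–C5/C10, ring B C5–C10) carries a tetrahydrofuran (O–C9–C11–C12–C13) spiro at C9, and this is spiro-joined at C13 to a γ-lactone (C13–C14–C15(=O)–O–C16). Six of the seven stereocentres are contiguous on the decalin: the 3β-hydroxyl beside quaternary C4 (CH2OH α, methyl β), H-5α, the 10β-methyl, the fully substituted C9 (oxygen α, C11 β) and C8 (methyl α). The seventh, C13 (R), is separated from C9 only by the ether oxygen and two CH2 groups. The fragile groups are the β-alkoxy lactone (retro-oxa-Michael opening under base would erase C13), the two tertiary ether carbons towards acid, and the free 1,3-diol. The real difficulties are C9, an oxygen-bearing tetrasubstituted carbon between quaternary C10 and C8; quaternary C4 with one oxidised substituent; and C13, whose two faces differ only in CH2C(=O) against CH2O. The key step exploits the correspondence of the C3 hydroxyl next to C4, the trans C5/C10 fusion and the C9 oxygen with an epoxide, one E-trisubstituted alkene and a nitrile on a single acyclic chain, so that rings A and B close together and C9 is left as a ketone.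

## Logic of the disconnections

19 to 18: the O–Si bond at C18 is cut. The primary alcohol must stay masked from the silylation onwards, while the hindered secondary C3 hydroxyl can travel free, so one protecting group serves the whole route. The forward step must be non-basic, because base would reopen the β-alkoxy lactone and scramble C13.

18 to 17: the C13–O ether bond is cut (retro-oxa-Michael). It is the one bond at C13 that can be formed reversibly, and cutting it turns both spiro rings into a planar butenolide on a side chain and removes C13 as a stereocentre. The forward step asks a tertiary alcohol to add 5-exo to a β,β-disubstituted acceptor, with little facial bias to be expected, so separation and recycling of the wrong epimer are part of the plan.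

17 to 14: the C15 carbonyl and the C16 methylene are traced back to a 3-substituted furan. The furan is a robust latent butenolide that survives organometallic chemistry, and the side chain becomes a simple heteroarylmethyl unit. The oxidation must place the carbonyl at C15 and not at C16.

14 to 11 and 12 (through 13): the C11–C12 bond is cut. C11 is a primary carbon on C9 and the only accessible electrophilic site near that centre, and the five side-chain carbons then come from a commercial halide. The forward step needs SN2 attack at the CH2 of a hindered spiro-epoxide by the exocyclic carbon of an ambident furylmethyl metal, without Lewis-acid rearrangement of the epoxide.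

11 to 10 to 9: the epoxide C–O bonds and then C9=C11 are cut. A carbon nucleophile added directly to the C9 ketone would enter from the open α face and give the 9β-alcohol. Epoxidising the methylene compound from that same α face puts oxygen α and carbon β, as required. The demands are methylenation of a neopentyl ketone and α-selective epoxidation.

9 to 7 (through 8): C4–C5 and C9–C10 are cut. Two rings and the centres C4, C5 and C10 collapse to an acyclic chain whose only controlled stereochemistry is one epoxide, with the nitrile carbon as the future C9. A check of 7 and 9 against 19 (atom mapping and all stereocentres) shows them consistent, so their structures needed no correction. The precursor design is kept and specified as follows: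
- C8 is left unset, because it is corrected by equilibration at the ketone stage.
- C18 carries the bulky tert-butyldiphenylsilyl ether, both to favour the equatorial position at the planar C4 radical and because a free alcohol would invite β-elimination.
- The forward step needs the nitrile addition to outrun termination of the C10 radical.

7 to 5 and 6, and 5 to 4: the O–Si bond and the two epoxide C–O bonds are cut. The free (E)-allylic alcohol is the substrate for reagent-controlled epoxidation, which sets C3 and the absolute configuration of everything that follows. The forward step must epoxidise only the allylic alkene and needs the L-(+)-tartrate.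

4 to 3 to 1 and 2: the allylic C18–O bond and the C8–C9 bond are cut. Compound 1 already contains C1–C8 and C17–C20 with the E-alkene, so only one oxygen and the nitrile carbon are missing. The forward steps need site- and E-selective oxidation of the terminal methyl group and reductive cyanation of a methyl ketone.

## Other disconnections considered

Alternative 1: The cut is the C9–C11 bond, with C12 and C13 arriving as a cyclopropane and the C9–O bond made afterwards by oxygen insertion. In the forward step the α-oxaspiropentane A2 would be ionised at C9–O by LiBF4, and a cyclopropane CH2 would shift to C9 to give the spiro-cyclobutanone A1. A later Baeyer–Villiger oxidation of A1 would insert the C9 oxygen with retention.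
- In its favour: the shift is driven by strain release and no external nucleophile has to reach the neopentyl position. A shift anti to the departing oxygen would set C11 β and, after insertion, oxygen α. On these two points it is better than step 8 of the chosen plan, which needs an ambident nucleophile and an SN2 reaction beside a quaternary carbon.
- Equal: it starts from a C9 ketone of the kind of 9, so it neither helps nor harms the ring construction.
- Against it: A2 needs its oxygen on the α face, whereas a sulfur ylide would deliver carbon from that face. A2 would therefore require olefination with a cyclopropylidene ylide and α-epoxidation at a very hindered carbonyl. Stereospecificity at a tertiary cationic centre is not assured. After A1 the carbonyl carbon C13 must still receive C14 and C16 and be lactonised, with no handle for C13 and with an acetonide exchange added.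
- Step economy: several steps longer than the chosen plan, which reaches the same bonds from 11 in three steps and can equilibrate C13.

Alternative 2: The cut is the C13–C14 bond. In the forward step Rh2(OAc)4 would decompose the diazoacetate A4 and the carbenoid would insert into the C13–H bond to give the target diacetate A3, followed by removal of two acetates.
- In its favour: insertion goes with retention, so C13 would be fixed earlier, at a secondary ether carbon where ordinary stereocontrol is available. In fidelity at C13 this is better than the reversible oxa-Michael closure of the chosen plan. The C–H bond is activated by the ether oxygen and the 1,5-relationship gives the five-membered lactone.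
- Against it: acceptor-only carbenoids from diazoacetates are unselective. Oxonium-ylide formation at the tetrahydrofuran oxygen, insertion into the C12 methylene and dimerisation would compete. Both hydroxyls must be capped and released. A4 itself needs a tetrahydrofuran with a defined C13–H centre and a diazo ester, which costs steps.
- Comparison: it does nothing for rings A and B or for C9 (equal to the chosen plan there); mechanistically it is a concerted insertion against a conjugate addition; it is longer overall because of protecting-group and diazo handling.

Alternative 3: The cuts are C8–C9 and C13–C16 (retro-[4+2]). In the forward step the furan–alkyne A6 would be heated so that the 2,5-disubstituted furan adds across the tethered terminal alkyne, giving the ring B-fused 7-oxanorbornadiene A5.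
- In its favour: two bonds, ring B and the oxygen bridge form in one reagent-free step, and the bridge locks C9 and C13 relative to each other. This is better than the chosen plan for the C9/C13 relationship.
- Against it: an unactivated alkyne and a furan need high temperature and the addition is reversible. Which face of the furan adds relative to quaternary C10 is not obviously controlled. A5 contains a C8=C16 bond absent from the target, so that bond must be cleaved and C11=C12 reduced selectively. C17 is missing and would have to be added at C8 with the 8α configuration. Ring A with C3, C4, C5 and C10 must be built beforehand.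
- Comparison: the chosen plan makes rings A and B and three stereocentres from an acyclic chain in one step and carries C17 from the start; alternative 3 is clearly longer.

Key step: step 5

Remarks on the chemistry: labdane numbering is used throughout, also for the acyclic chain. Compounds 3 to 8 are carried as mixtures at C8. The (3S,4S)-epoxide of 7 corresponds to L-(+)-diethyl tartrate in step 3. The two C13 epimers formed in step 10 are assumed to be separable by chromatography.

## Route

Step 1
Reactants: 1 geranylacetone [(5E)-6,10-dimethylundeca-5,9-dien-2-one]; 2 tosylmethyl isocyanide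
Product: 3 (5E)-2,6,10-trimethylundeca-5,9-dienenitrile (racemic at the nitrile-bearing carbon)
Conditions: t-BuOK, DME, EtOH (2 equiv), 0 °C to 40 °C
Reagents that add atoms: none
Why: Van Leusen reductive cyanation converts the methyl ketone into the one-carbon-longer secondary nitrile and leaves both trisubstituted alkenes untouched. The new centre is racemic, which is harmless because it becomes the epimerisable C8 of ketone 9.

Step 2
Reactants: 3
Product: 4 (5E,9E)-11-hydroxy-2,6,10-trimethylundeca-5,9-dienenitrile
Conditions: SeO2 (5 mol%), t-BuOOH (70% aq.), salicylic acid (10 mol%), CH2Cl2, 0 °C to rt, stopped before full conversion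
Reagents that add atoms: tert-butyl hydroperoxide, CC(C)(C)OO; selenium dioxide, O=[Se]=O
Why: Riley allylic oxidation (ene reaction, then [2,3]-sigmatropic shift) selects the E-methyl group of a terminal isopropylidene unit in polyprenyl chains and gives the (E)-allylic alcohol. The internal alkene and the nitrile react more slowly, and partial conversion limits over-oxidation to the enal.

Step 3
Reactants: 4
Product: 5 (5E)-8-[(2S,3S)-3-(hydroxymethyl)-3-methyloxiran-2-yl]-2,6-dimethyloct-5-enenitrile
Conditions: Ti(OiPr)4 (10 mol%), L-(+)-diethyl tartrate (12 mol%), t-BuOOH (anhydrous), 4 Å MS, CH2Cl2, −20 °C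
Reagents that add atoms: tert-butyl hydroperoxide, CC(C)(C)OO
Why: Katsuki–Sharpless asymmetric epoxidation acts only on the allylic alcohol. With the L-(+)-tartrate this (E)-2-methylalk-2-en-1-ol should give the (2S,3S)-epoxide, which fixes C3 as 3S and with it the absolute configuration of the decalin.

Step 4
Reactants: 5; 6 tert-butyl(chloro)diphenylsilane
Product: 7 (5E)-8-[(2S,3S)-3-(tert-butyldiphenylsilyloxymethyl)-3-methyloxiran-2-yl]-2,6-dimethyloct-5-enenitrile
Conditions: imidazole, CH2Cl2, 0 °C to rt
Reagents that add atoms: none
Why: Standard silylation of a primary alcohol. The bulky, acid- and base-stable silyl ether prevents β-elimination at the future C4 radical and is meant to favour the equatorial position of C18.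

Step 5
Reactants: 7
Product: 9 18-(tert-butyldiphenylsilyloxy)-3β-hydroxy-11,12,13,14,15,16-hexanorlabdan-9-one (8α-methyl trans-decalin), via NH ketimine 8 (not isolated)
Conditions: Cp2TiCl2 (20 mol%), Mn dust, 2,4,6-collidine·HCl, THF (degassed, 0.01 M), rt, slow addition of 7; then 1 M HCl/THF, rt; then K2CO3, MeOH, rt
Reagents that add atoms: water, O
Why: Proposed new method: Cp2TiCl (trivalent titanium, formed from Cp2TiCl2 and Mn) should open the epoxide by single-electron transfer at the tertiary carbon to give the C4 radical beside a C3 titanium alkoxide; this radical closes ring A by 6-endo-trig addition to C5 of the E-alkene, the resulting tertiary C10 radical closes ring B by 6-exo-dig addition to the nitrile carbon C9, and the iminyl radical is reduced by a second Cp2TiCl and protonated by collidinium to ketimine 8, which acid work-up hydrolyses to the ketone. The closest known reaction types are the Cp2TiCl bicyclisation of epoxypolyprenes and the Cp2TiCl cyclisation of epoxy nitriles to β-hydroxy ketones; joining them in one cascade through an intervening alkene is the untested part. C3 is carried over from the Sharpless epoxide because its C–O bond is never broken. C5 and C10 should follow from a chair–chair transition state with the C3 titanium alkoxide equatorial and the E-alkene, which puts H-5 α and the C10 methyl β (trans fusion). C4 is set at a planar radical, so the 4α (equatorial) position of the silyloxymethyl group rests on that bulky group avoiding the 1,3-diaxial contact with the C10 methyl and must be confirmed by NOE. C8 enters as a mixture and is corrected by K2CO3 after hydrolysis, the 8α (equatorial) methyl being strongly preferred because the 8β epimer is syn-diaxial to the C10 methyl. The step needs the slow nitrile addition to outrun elimination or reduction of the C10 radical; the low stationary concentration of Cp2TiCl under catalytic high-dilution conditions, the steric shielding of a tertiary radical against titanium trapping and activation of the nitrile by coordination to titanium are what should secure this.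

Step 6
Reactants: 9
Product: 10 18-(tert-butyldiphenylsilyloxy)-12,13,14,15,16-pentanorlabd-9(11)-en-3β-ol (9-methylene decalin)
Conditions: Ph3PCH3Br, t-BuOK, toluene, 90 °C
Reagents that add atoms: methyltriphenylphosphonium bromide, C[P+](c1ccccc1)(c1ccccc1)c1ccccc1.[Br-]
Why: Wittig methylenation under the hot alkoxide conditions used for hindered ketones, with excess ylide to cover the free C3 hydroxyl. C8 stays 8α because that epimer is the thermodynamic one under base and the alkene cannot epimerise afterwards.

Step 7
Reactants: 10
Product: 11 9α,11-epoxy-18-(tert-butyldiphenylsilyloxy)-12,13,14,15,16-pentanorlabdan-3β-ol (spiro-oxirane with oxygen on the α face)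
Conditions: mCPBA, NaHCO3, CH2Cl2, 0 °C
Reagents that add atoms: mCPBA (3-chloroperoxybenzoic acid), OOC(=O)c1cccc(Cl)c1
Why: Prilezhaev epoxidation. The peracid should approach the exocyclic alkene from the α face, away from the axial C10 methyl on the neighbouring carbon, so that oxygen ends up 9α and C11 9β as in the target; the buffer prevents acid-induced rearrangement of the spiro-epoxide.

Step 8
Reactants: 11; 12 3-(bromomethyl)furan
Product: 14 18-(tert-butyldiphenylsilyloxy)-15,16-epoxylabda-13(16),14-diene-3β,9α-diol, via furan-3-ylmethylmagnesium bromide 13 (not isolated)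
Conditions: 12, Mg, THF, 0 °C; then 11, CuI (10 mol%), THF, −30 °C to 0 °C; aq. NH4Cl
Reagents that add atoms: none
Why: Copper-catalysed SN2 opening of a 1,1-disubstituted epoxide at its CH2 terminus by a Grignard reagent forms C11–C12 and leaves the C9–O bond, hence the 9α-hydroxyl, untouched. One equivalent of 13 is spent on the C3 hydroxyl, and copper catalysis at low temperature is chosen to favour coupling at the exocyclic carbon of the furylmethyl unit and to suppress magnesium-halide-induced epoxide rearrangement.

Step 9
Reactants: 14
Product: 17 18-(tert-butyldiphenylsilyloxy)-3β,9α-dihydroxylabd-13-en-15,16-olide, via furan endoperoxide 15 (not isolated), via γ-hydroxybutenolide 16 (not isolated)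
Conditions: O2, hν, tetraphenylporphyrin, i-Pr2NEt, CH2Cl2, −78 °C; then NaBH4, MeOH, 0 °C; 1 M HCl to pH 3
Reagents that add atoms: oxygen, O=O
Why: Singlet oxygen adds [4+2] to the furan, and the hindered amine removes the less shielded bridgehead proton at C15 (Kornblum–DeLaMare fragmentation), which places the carbonyl at C15 and the hydroxyl at C16. Borohydride then reduces the ring-opened C16 aldehyde and acidification relactonises to the β-substituted butenolide; no stereocentre of the target is formed here.

Step 10
Reactants: 17
Product: 18 (13R)-18-(tert-butyldiphenylsilyloxy)-9α,13-epoxy-3β-hydroxylabdan-15,16-olide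
Conditions: DBU, toluene, 50 °C; chromatographic separation of the C13 epimers and resubmission of the 13S epimer
Reagents that add atoms: none
Why: Intramolecular oxa-Michael addition (5-exo-trig) of the tertiary 9α-hydroxyl to C13 of the butenolide closes the tetrahydrofuran and saturates the lactone. C9 is already fixed, whereas C13 forms under reversible (retro-Michael) conditions with little inherent bias between its faces, so the 13R epimer is separated and the 13S epimer re-equilibrated.

Step 11
Reactants: 18
Product: 19 (13R)-9α,13-epoxy-3β,18-dihydroxylabdan-15,16-olide (CNP0274732.3)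
Conditions: TBAF, AcOH, THF, rt
Reagents that add atoms: none
Why: Fluoride cleaves the primary silyl ether. Buffering with acetic acid keeps the medium non-basic, so the β-alkoxy lactone cannot open by retro-Michael reaction and C13 is preserved.

## Compound list

1 | geranylacetone, (5E)-6,10-dimethylundeca-5,9-dien-2-one | CC(=O)CC/C=C(C)/CCC=C(C)C | starting material
2 | tosylmethyl isocyanide | Cc1ccc(cc1)S(=O)(=O)C[N+]#[C-] | starting material
3 | (5E)-2,6,10-trimethylundeca-5,9-dienenitrile (racemic) | N#CC(C)CC/C=C(\C)CCC=C(C)C | intermediate
4 | (5E,9E)-11-hydroxy-2,6,10-trimethylundeca-5,9-dienenitrile | N#CC(C)CC/C=C(\C)CC/C=C(\C)CO | intermediate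
5 | (5E)-8-[(2S,3S)-3-(hydroxymethyl)-3-methyloxiran-2-yl]-2,6-dimethyloct-5-enenitrile (C8 epimers) | N#CC(C)CC/C=C(\C)CC[C@@H]1O[C@@]1(C)CO | intermediate
6 | tert-butyl(chloro)diphenylsilane | CC(C)(C)[Si](Cl)(c1ccccc1)c1ccccc1 | starting material
7 | (5E)-8-[(2S,3S)-3-(tert-butyldiphenylsilyloxymethyl)-3-methyloxiran-2-yl]-2,6-dimethyloct-5-enenitrile (C8 epimers) | N#CC(C)CC/C=C(\C)CC[C@@H]1O[C@@]1(C)CO[Si](c1ccccc1)(c1ccccc1)C(C)(C)C | intermediate
8 | NH ketimine of 9 (9-imino decalin, C8 epimers; not isolated) | CC1CC[C@H]2[C@](C)(CO[Si](c3ccccc3)(c3ccccc3)C(C)(C)C)[C@@H](O)CC[C@]2(C)C1=N | intermediate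
9 | 18-(tert-butyldiphenylsilyloxy)-3β-hydroxy-11,12,13,14,15,16-hexanorlabdan-9-one (5α-H, 8α-methyl, 10β-methyl) | C[C@@H]1CC[C@H]2[C@](C)(CO[Si](c3ccccc3)(c3ccccc3)C(C)(C)C)[C@@H](O)CC[C@]2(C)C1=O | intermediate
10 | 18-(tert-butyldiphenylsilyloxy)-12,13,14,15,16-pentanorlabd-9(11)-en-3β-ol | C[C@@H]1CC[C@H]2[C@](C)(CO[Si](c3ccccc3)(c3ccccc3)C(C)(C)C)[C@@H](O)CC[C@]2(C)C1=C | intermediate
11 | 9α,11-epoxy-18-(tert-butyldiphenylsilyloxy)-12,13,14,15,16-pentanorlabdan-3β-ol | C[C@@H]1CC[C@H]2[C@](C)(CO[Si](c3ccccc3)(c3ccccc3)C(C)(C)C)[C@@H](O)CC[C@]2(C)[C@@]14CO4 | intermediate
12 | 3-(bromomethyl)furan | BrCc1ccoc1 | starting material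
13 | furan-3-ylmethylmagnesium bromide (not isolated) | Br[Mg]Cc1ccoc1 | intermediate
14 | 18-(tert-butyldiphenylsilyloxy)-15,16-epoxylabda-13(16),14-diene-3β,9α-diol | C[C@@H]1CC[C@H]2[C@](C)(CO[Si](c3ccccc3)(c3ccccc3)C(C)(C)C)[C@@H](O)CC[C@]2(C)[C@@]1(O)CCc4ccoc4 | intermediate
15 | furan endoperoxide of 14 (15,16-epidioxide of the 15,16-epoxy-13-ene, bridgehead epimers; not isolated) | C[C@@H]1CC[C@H]2[C@](C)(CO[Si](c3ccccc3)(c3ccccc3)C(C)(C)C)[C@@H](O)CC[C@]2(C)[C@@]1(O)CCC4=CC5OOC4O5 | intermediate
16 | 18-(tert-butyldiphenylsilyloxy)-3β,9α,16-trihydroxylabd-13-en-15,16-olide (C16 epimers; not isolated) | C[C@@H]1CC[C@H]2[C@](C)(CO[Si](c3ccccc3)(c3ccccc3)C(C)(C)C)[C@@H](O)CC[C@]2(C)[C@@]1(O)CCC4=CC(=O)OC4O | intermediate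
17 | 18-(tert-butyldiphenylsilyloxy)-3β,9α-dihydroxylabd-13-en-15,16-olide | C[C@@H]1CC[C@H]2[C@](C)(CO[Si](c3ccccc3)(c3ccccc3)C(C)(C)C)[C@@H](O)CC[C@]2(C)[C@@]1(O)CCC4=CC(=O)OC4 | intermediate
18 | (13R)-18-(tert-butyldiphenylsilyloxy)-9α,13-epoxy-3β-hydroxylabdan-15,16-olide | C[C@@H]1CC[C@H]2[C@](C)(CO[Si](c3ccccc3)(c3ccccc3)C(C)(C)C)[C@@H](O)CC[C@]2(C)[C@@]14CC[C@@]5(COC(=O)C5)O4 | intermediate
19 | (13R)-9α,13-epoxy-3β,18-dihydroxylabdan-15,16-olide (CNP0274732.3) | C[C@@H]1CC[C@H]2[C@](C)(CO)[C@@H](O)CC[C@]2(C)[C@@]12CC[C@@]1(COC(=O)C1)O2 | target

## Step count and least certain steps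

Total: 11 steps. Longest linear sequence: 11 steps (1 to 19); 2, 6 and 12 are commercial and enter directly.

Step 5 (key step, proposed new method). The most likely failure is early termination of the C10 radical by elimination to an alkene or by hydrogen abstraction from THF, because 6-exo addition of a tertiary radical to a nitrile is slow. The second risk is poor facial control at the planar C4 radical, which would put the silyloxymethyl group axial. The fallback uses known chemistry, sets out from 7 and comes back at 9. The nitrile of 7 would be reduced (DIBAL-H, CH2Cl2, −78 °C, Rochelle-salt work-up) to aldehyde F1 and homologated with the Ohira–Bestmann reagent (K2CO3, MeOH) to terminal alkyne F2. Deprotonation (n-BuLi, THF, −78 °C) and alkylation with Me3SiCH2OTf would give propargylsilane F3. A Lewis acid (MeAlCl2, CH2Cl2, −78 °C) would then trigger a cationic epoxy-ene cyclisation terminated by the propargylsilane, the established Johnson-type terminator, to give exocyclic allene F4. In this mode C4 is set by anti opening of the epoxide and not at a planar radical. Ozonolysis of the allene (O3, CH2Cl2, −78 °C, then Me2S) and K2CO3/MeOH equilibration of C8 would deliver 9.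

Step 10. The likely problems are poor facial selectivity at C13, because the two faces of the butenolide differ only in CH2C(=O) against CH2O, and incomplete closure if the equilibrium does not lie fully on the spiro side. The fallback sets out from 11 and comes back at 18.
- 11 would be opened at C11 by the dianion of 3-methylbut-3-en-1-ol (n-BuLi, TMEDA, Et2O–hexane, then 11 in THF) to give 13(16)-ene triol F5.
- A catalyst-controlled epoxidation of the primary homoallylic alcohol (chiral bishydroxamic acid ligand with VO(OiPr)3 or Hf(OtBu)4, cumene hydroperoxide; ligand enantiomer to be chosen by experiment) would give (13S)-13,16-epoxide F6.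
- Acid (CSA, CH2Cl2) would let the 9α-hydroxyl open it at C13 with inversion (5-exo) to (13R)-9α,13-epoxy-15,16-diol F7.
- Oxidative lactonisation with TEMPO/PhI(OAc)2, which should select the unhindered C15 alcohol over the neopentyl C16 alcohol, would give 18.

C13 would then be set irreversibly by a reagent and not by an equilibrium.

Step 8. The likely problems are coupling through C2 of the furan ring in place of the exocyclic carbon (the furylmethyl Grignard reagent is ambident), slow substitution at a CH2 beside a fully substituted carbon, and magnesium-halide-induced rearrangement of the spiro-epoxide to the C9 aldehyde. The fallback sets out from 12 and 11 and comes back at 14. 12 would be converted with PhSO2Na (DMF, rt) into 3-(phenylsulfonylmethyl)furan F8. Its α-sulfonyl carbanion (n-BuLi, THF–HMPA, −78 °C to rt) can react only at the exocyclic carbon and carries no magnesium halide; opening of 11 would give γ-hydroxy sulfone F9. Reductive desulfonylation (sodium amalgam, Na2HPO4, MeOH, −20 °C) would give 14.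

Step 6. The likely problem is slow or failed addition of the phosphorus ylide to the C9 carbonyl, which is flanked by quaternary C10 and tertiary C8, with enolisation taking over. The fallback sets out from 9 and comes back at 10. Me3SiCH2Li with CeCl3 (THF, −78 °C to 0 °C), a small and weakly basic nucleophile, would add from the α face to give β-hydroxysilane F10. Peterson elimination (KH, THF, 0 °C to rt) would then give 10.

## Further compounds

F1 | step 5 | (5E)-8-[(2S,3S)-3-(tert-butyldiphenylsilyloxymethyl)-3-methyloxiran-2-yl]-2,6-dimethyloct-5-enal (C8 epimers) | O=CC(C)CC/C=C(\C)CC[C@@H]1O[C@@]1(C)CO[Si](c1ccccc1)(c1ccccc1)C(C)(C)C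
F2 | step 5 | (6E)-9-[(2S,3S)-3-(tert-butyldiphenylsilyloxymethyl)-3-methyloxiran-2-yl]-3,7-dimethylnon-6-en-1-yne (C8 epimers) | C#CC(C)CC/C=C(\C)CC[C@@H]1O[C@@]1(C)CO[Si](c1ccccc1)(c1ccccc1)C(C)(C)C
F3 | step 5 | (7E)-10-[(2S,3S)-3-(tert-butyldiphenylsilyloxymethyl)-3-methyloxiran-2-yl]-4,8-dimethyl-1-(trimethylsilyl)dec-7-en-2-yne (C8 epimers) | C[Si](C)(C)CC#CC(C)CC/C=C(\C)CC[C@@H]1O[C@@]1(C)CO[Si](c1ccccc1)(c1ccccc1)C(C)(C)C
F4 | step 5 | 18-(tert-butyldiphenylsilyloxy)-13,14,15,16-tetranorlabda-9(11),11-dien-3β-ol (9-vinylidene decalin, C8 epimers) | CC1CC[C@H]2[C@](C)(CO[Si](c3ccccc3)(c3ccccc3)C(C)(C)C)[C@@H](O)CC[C@]2(C)C1=C=C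
F5 | step 10 | 18-(tert-butyldiphenylsilyloxy)labd-13(16)-ene-3β,9α,15-triol | C[C@@H]1CC[C@H]2[C@](C)(CO[Si](c3ccccc3)(c3ccccc3)C(C)(C)C)[C@@H](O)CC[C@]2(C)[C@@]1(O)CCC(=C)CCO
F6 | step 10 | (13S)-18-(tert-butyldiphenylsilyloxy)-13,16-epoxylabdane-3β,9α,15-triol | C[C@@H]1CC[C@H]2[C@](C)(CO[Si](c3ccccc3)(c3ccccc3)C(C)(C)C)[C@@H](O)CC[C@]2(C)[C@@]1(O)CC[C@]4(CCO)CO4
F7 | step 10 | (13R)-18-(tert-butyldiphenylsilyloxy)-9α,13-epoxylabdane-3β,15,16-triol | C[C@@H]1CC[C@H]2[C@](C)(CO[Si](c3ccccc3)(c3ccccc3)C(C)(C)C)[C@@H](O)CC[C@]2(C)[C@@]14CC[C@](CO)(CCO)O4
F8 | step 8 | 3-[(phenylsulfonyl)methyl]furan | O=S(=O)(Cc1ccoc1)c1ccccc1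
F9 | step 8 | 18-(tert-butyldiphenylsilyloxy)-15,16-epoxy-12-(phenylsulfonyl)labda-13(16),14-diene-3β,9α-diol (C12 epimers) | C[C@@H]1CC[C@H]2[C@](C)(CO[Si](c3ccccc3)(c3ccccc3)C(C)(C)C)[C@@H](O)CC[C@]2(C)[C@@]1(O)CC(c4ccoc4)S(=O)(=O)c5ccccc5
F10 | step 6 | 18-(tert-butyldiphenylsilyloxy)-11-(trimethylsilyl)-12,13,14,15,16-pentanor-9-epi-labdane-3β,9-diol (9β-hydroxyl, CH2SiMe3 α) | C[C@@H]1CC[C@H]2[C@](C)(CO[Si](c3ccccc3)(c3ccccc3)C(C)(C)C)[C@@H](O)CC[C@]2(C)[C@]1(O)C[Si](C)(C)C
A1 | alternative 1 | C9 spiro-cyclobutanone (C9, C11, C12, C13), 3,18-acetonide | C[C@@H]1CC[C@H]2[C@]5(C)COC(C)(C)O[C@H]5CC[C@]2(C)[C@@]13CCC3=O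
A2 | alternative 1 | C9 α-oxaspiropentane (oxygen α, cyclopropane carbon β), 3,18-acetonide | C[C@@H]1CC[C@H]2[C@]5(C)COC(C)(C)O[C@H]5CC[C@]2(C)[C@]13OC34CC4
A3 | alternative 2 | (13R)-3β,18-diacetoxy-9α,13-epoxylabdan-15,16-olide (target diacetate) | C[C@@H]1CC[C@H]2[C@](C)(COC(C)=O)[C@@H](OC(C)=O)CC[C@]2(C)[C@@]12CC[C@@]1(COC(=O)C1)O2
A4 | alternative 2 | 3β,18-diacetoxy-9α,13-epoxy-14,15-dinorlabdan-16-yl diazoacetate | C[C@@H]1CC[C@H]2[C@](C)(COC(C)=O)[C@@H](OC(C)=O)CC[C@]2(C)[C@@]12CC[C@@H](COC(=O)C=[N+]=[N-])O2
A5 | alternative 3 | ring B-fused 7-oxanorbornadiene (C8=C16 and C11=C12, methyl ester at C15, 3,18-acetonide) | C1(CC[C@H]2[C@]5(C)COC(C)(C)O[C@H]5CC[C@]2(C)[C@@]13C=C[C@]4(CC(=O)OC)O3)=C4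
A6 | alternative 3 | 2,5-disubstituted furan with tethered terminal alkyne (furan on C10, methyl acetate arm on C13, 3,18-acetonide) | C#CCC[C@H]1[C@]2(C)COC(C)(C)O[C@H]2CC[C@]1(C)c3ccc(CC(=O)OC)o3
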